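The summer run, charged at 0.68 M partner, shows you the mono adduct rising and falling: it reads 50% at 6.00 min, 52% at 10.0 min and 28% at 25.0 min. The new flasks are to be read at one fixed time, and their charges differ.

the same everywhere: starting material 0.050 M

| run | partner | remark | time |
|---|---|---|---|
| autumn | 0.0079 M | run made earlier |  |
| summer | 0.68 M | run made earlier |  |
| south-east | 0.00600 M |  | 25 min |
| west | 0.0150 M |  | 25 min |
| south | 0.0500 M |  | 25 min |
| north | 0.150 M |  | 25 min |
| north-west | 0.500 M |  | 25 min |

| run | time / min | mono adduct / % |
|---|---|---|
| autumn | 4.00 | 4 |
| autumn | 8.00 | 2 |
| autumn | 12.0 | 0 |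
| autumn | 15.0 | 3 |
| autumn | 20.0 | 6 |
| autumn | 25.0 | 5 |
| summer | 2.00 | 29 |
| summer | 3.00 | 36 |
| summer | 6.00 | 50 |
| summer | 10.0 | 52 |
| summer | 15.0 | 42 |
| summer | 25.0 | 28 |

(readings scatter by 2 percentage points)

- the analysis behind the earlier runs scatters by 2 percentage points, standard deviation
- "hardly changes" means that all values lie within two and a half points (for a concentration: within two and a half percent of the largest)

1. amount of mono adduct at the end, in percent of the starting material charged for south-east, west, south, north, north-west, in this order
2. how that number moves from the first to the last of them (falls all the way / falls, then rises / rises, then falls / rises all the way / hardly changes)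

So count turnovers. My own assumption is that each step runs at a rate proportional to [partner], with [partner] staying near its charge (pseudo-first-order). A flask's turnovers then grow with [partner] times time. The summer peak, read between those first two times at about 8.00 min, gives 326 M·s, the peak dose, which is [partner] times time at the top of the mono adduct curve. At 25 min the north flask has 225 M·s, less than the peak dose, and the north-west flask has 750 M·s, more than the peak dose. So I expect the row to rise and then fall, with its top at a charge of 218 mM.

The forecast gives 3.4%, 8%, 23%, 45% and 36%, so rises, then falls, “with a maximum near 0.2 M”.

The flasks give 3.42%, 8.26%, 24.0%, 48.0% and 38.5%, so rises, then falls.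

    starting material + partner → mono adduct + by-product (k = 0.310 M⁻¹ min⁻¹)
    partner + mono adduct → double product + by-product (k = 0.130 M⁻¹ min⁻¹)
    crystals ⇌ by-product, rate k3*(cs3 - [by-product]) while solid is left; crystals form when [by-product] > cs3 (solubility = 24.0 mM, k = 0.740 min⁻¹)
    starting material → decomposition product (k = 2.20 × 10⁻⁴ min⁻¹)
    partner → decomposed reagent (k = 0.00810 min⁻¹)

The row turns at 0.24 M, which over 25 min makes 367 M·s, beside the peak dose of 326 M·s. Now watch the south flask at 250 min: its charge times time is 750 M·s, more than the peak dose. But its partner stands at 0.859% of charge, its mono adduct at 43.8% and its double product at 8.22%.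

The readings stem from a simulated flask on assumed constants; noise was put on by code.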